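In a closed stirred flask the earlier runs turned two settings, time and reagent, so I ask what each does before I reckon anything.

| flask | starting material | reagent | remark | time |
|---|---|---|---|---|
| Sunday's | 0.20 M | 0.26 M | run made earlier |  |
| Wednesday's | 0.20 M | 0.17 M | run made earlier |  |
| Thursday's | 0.20 M | 0.39 M | run made earlier |  |
| zeta | 0.20 M | 0.260 M (fed, over 8.00 h) | a stirred flask in which reagent is dosed at a steady rate over 8.00 h without added volume, worked up at 10 h | 10 h |
| epsilon | 0.20 M | 0.260 M | a single well-mixed tank run continuously and read at steady state, 10 h in it on average |  |
| theta | 0.20 M (fed, over 8.00 h) | 0.260 M | all but starting material at the start; starting material goes in evenly over 8.00 h, the run ends at 10 h | 10 h |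
| beta | 0.20 M | 0.260 M | everything together in a closed stirred flask, run for 10 h | 10 h |

| run | time / h | target / % | starting material / % |
|---|---|---|---|
| Sunday's | 2.50 | 61 | 0 |
| Sunday's | 5.00 | 61 | 0 |
| Sunday's | 8.00 | 57 | 2 |
| Sunday's | 10.0 | 63 | 1 |
| Wednesday's | 1.33 | 49 | 12 |
| Wednesday's | 4.00 | 42 | 6 |
| Wednesday's | 6.00 | 42 | 2 |
| Wednesday's | 10.0 | 41 | 1 |
| Thursday's | 2.50 | 70 | 0 |
| Thursday's | 5.00 | 75 | 0 |
| Thursday's | 8.00 | 72 | 0 |
| Thursday's | 10.0 | 74 | 0 |

(each reading ± 2 percentage points)

- the stated concentrations are those of everything mixed, before any reaction; amounts are the same in each set-up
- the numbers in the tables scatter with a standard deviation of 2 percentage points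
- the feed brings no volume worth counting
- the earlier runs were made in a closed, stirred flask

- the set-up with the highest amount of target at the outlet or at the end, in percent of the starting material put in ("none" if the first two lie within 2 percentage points) (zeta / epsilon / theta / beta / none)
- amount of target at the outlet or at the end, in percent of the starting material put in, zeta
- amount of target at the outlet or at the end, in percent of the starting material put in, epsilon
- amount of target at the outlet or at the end, in percent of the starting material put in, theta
- amount of target at the outlet or at the end, in percent of the starting material put in, beta

By hand, more time should add target while starting material remains. In Sunday's run target reads 61% at 2.50 h and 63% at 10.0 h, inside the scatter of 2 percentage points, with starting material at 0% and 1%, so time past that point gains nothing I can read.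

By hand, more reagent should give more target, roughly in step with the charge. Wednesday's run ends at 41% with 0.17 M of reagent and Sunday's at 63% with 0.26 M. So I freeze one number, g, the yield on reagent: the concentration of target at the end per concentration of reagent charged, 0.482 from Wednesday's run. Sunday's run reads 0.485, but Thursday's, with 0.39 M, reads a lower 0.379. I therefore hold g to a flask charged at once with 0.20 M of starting material and reagent up to Sunday's level.

Beta is such a flask, and g gives it 62.7%. In Wednesday's run target falls from 49% to 41% while starting material falls from 12% to 1%. For zeta, where reagent trickles in beside starting material, I make a rough guess of my own and reckon it as a flask charged with half the reagent. That gives 31.4%, less than beta. Theta and epsilon lack the 0.20 M of starting material with which each earlier run began, so g gives me no number for them.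

The forecast says zeta 35%, epsilon 39%, theta 61% and beta 61%, and for the best none: “Beta and theta tie, so best is none.” Its zeta is higher than my 31.4%, and its beta is lower than my 62.7%.

    starting material + reagent → target, rate k1*[starting material]^1.5*[reagent] (k = 0.0160 M⁻¹·⁵ s⁻¹)
    starting material + target → side product (k = 0.00160 M⁻¹ s⁻¹)

The best is beta: beta gives 61.0%, theta 50.5%, epsilon 35.3% and zeta 25.6%. With the step of starting material + target struck out, zeta minus beta is −2.5 points instead of −35 points. Zeta's 25.6% stands below the 31.4% I reckoned from g with half the reagent. In a flask like beta with 0.16 M of reagent, g gives 38.6%, and the computed result is 37.2%.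

Readings and results were computed for substances that don't exist; scatter was added.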